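**Retrosynthetic overview**
- The butenolide (ring B) is bought preformed as tetronic acid and attached last: target ⇒ (E,E)-dienyl iodide + 4-(tributylstannyl)furan-2(5H)-one (Stille coupling). The iodide comes from the enal (Takai olefination), which comes from the allylic alcohol.
- The (E)-α-alkylidene lactone is cut at the exocyclic C=C: lithium enolate of (S)-5-(2-methylprop-1-enyl)-γ-butyrolactone + a C12 aldehyde (aldol addition, then mesylate elimination).
- The C12 aldehyde, with both trisubstituted (E)-alkenes already in place, comes from (2E,6E)-farnesol (silyl protection, terminal bromohydrin, epoxide, periodate cleavage).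
- The (S)-γ-lactone (ring A, the only ring made in the route, formed first) comes from prenal by asymmetric allylboration, selective hydroboration and oxidative lactonization.

Assumption: compounds 11–13 are racemic at the carbon that is later cleaved off and 16–17 are diastereomer mixtures at centres that are later destroyed, so these centres carry no descriptor; step 1 is expected to give about 92–96% ee, not full optical purity.

**Step 1**
Reactants: 1 3-methylbut-2-enal (prenal); 2 allylmagnesium bromide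
Product: 4 (S)-6-methylhepta-1,5-dien-4-ol, via borinate ester 3 (not isolated)
Conditions: (−)-Ipc2BOMe [from (+)-α-pinene], 2, Et2O, −78 °C to rt; then 1, −78 °C, 3 h; then 3 M NaOH, 30% H2O2, rt
Reagents that add atoms: none
Why: Brown asymmetric allylboration, in which the B-allyl reagent with isopinocampheyl groups from (+)-α-pinene delivers allyl through a chair six-membered transition state to the Si face of the aldehyde (1,2-addition only), setting the (S)-carbinol centre.

**Step 2**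
Reactants: 4 (S)-6-methylhepta-1,5-dien-4-ol
Product: 6 (S)-6-methylhept-5-ene-1,4-diol, via bis-borane adduct 5 (not isolated)
Conditions: 9-BBN dimer (2.4 equiv B–H), THF, 0 °C to rt, 6 h; then 3 M NaOH, 30% H2O2, 0 °C to rt
Reagents that add atoms: hydrogen peroxide, OO
Why: Hydroboration–oxidation, in which bulky 9-BBN adds anti-Markovnikov to the monosubstituted alkene far faster than to the trisubstituted one and C–B oxidation gives the primary alcohol without touching the carbinol centre.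

**Step 3**
Reactants: 6 (S)-6-methylhept-5-ene-1,4-diol
Product: 8 (S)-5-(2-methylprop-1-en-1-yl)dihydrofuran-2(3H)-one, via lactol 7 (not isolated)
Conditions: TEMPO (2,2,6,6-tetramethylpiperidin-1-oxyl, 0.2 equiv), PhI(OAc)2 (2.5 equiv), CH2Cl2, rt, 5 h
Reagents that add atoms: none
Why: Oxidative lactonization, in which the oxoammonium oxidant takes the unhindered primary alcohol first, the hydroxy aldehyde closes to lactol 7 and a second oxidation gives the γ-lactone (ring A) with the C–O stereocentre untouched.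

**Step 4**
Reactants: 9 (2E,6E)-farnesol
Product: 10 tert-butyl(diphenyl){[(2E,6E)-3,7,11-trimethyldodeca-2,6,10-trien-1-yl]oxy}silane
Conditions: TBDPSCl (1.1 equiv), imidazole (1.5 equiv), CH2Cl2, 0 °C to rt
Reagents that add atoms: tert-butyl(chloro)diphenylsilane (TBDPSCl), CC(C)(C)[Si](Cl)(c1ccccc1)c1ccccc1
Why: Silyl ether protection with the robust TBDPS group, which survives the halohydrin, periodate, enolate and amidine-base steps that follow.

**Step 5**
Reactants: 10 tert-butyl(diphenyl){[(2E,6E)-3,7,11-trimethyldodeca-2,6,10-trien-1-yl]oxy}silane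
Product: 11 (6E,10E)-3-bromo-12-[(tert-butyldiphenylsilyl)oxy]-2,6,10-trimethyldodeca-6,10-dien-2-ol (racemic)
Conditions: NBS (1.1 equiv), THF/H2O 4:1, 0 °C, 2 h
Reagents that add atoms: N-bromosuccinimide (NBS), O=C1CCC(=O)N1Br; water, O
Why: van Tamelen terminal bromohydrin formation, in which the most exposed and electron-rich terminal alkene forms the bromonium ion preferentially in aqueous THF and water opens it at the tertiary carbon.

**Step 6**
Reactants: 11 (6E,10E)-3-bromo-12-[(tert-butyldiphenylsilyl)oxy]-2,6,10-trimethyldodeca-6,10-dien-2-ol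
Product: 12 tert-butyl{[(2E,6E)-9-(3,3-dimethyloxiran-2-yl)-3,7-dimethylnona-2,6-dien-1-yl]oxy}diphenylsilane (racemic)
Conditions: K2CO3 (2 equiv), MeOH, rt, 2 h
Reagents that add atoms: none
Why: Intramolecular Williamson (SN2) closure of the tertiary alkoxide onto the neighbouring secondary bromide gives the epoxide.

**Step 7**
Reactants: 12 tert-butyl{[(2E,6E)-9-(3,3-dimethyloxiran-2-yl)-3,7-dimethylnona-2,6-dien-1-yl]oxy}diphenylsilane
Product: 14 (4E,8E)-10-[(tert-butyldiphenylsilyl)oxy]-4,8-dimethyldeca-4,8-dienal, via glycol 13 (not isolated)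
Conditions: H5IO6 (1.2 equiv), THF/Et2O, 0 °C, 1 h
Reagents that add atoms: none
Why: Acidic periodate opens the epoxide to glycol 13 and cleaves it (Malaprade glycol cleavage), releasing acetone and leaving the aldehyde that carries the former epoxide oxygen.

**Step 8 (key step)**
Reactants: 8 (S)-5-(2-methylprop-1-en-1-yl)dihydrofuran-2(3H)-one; 14 (4E,8E)-10-[(tert-butyldiphenylsilyl)oxy]-4,8-dimethyldeca-4,8-dienal
Product: 16 (5S)-3-{(4E,8E)-10-[(tert-butyldiphenylsilyl)oxy]-1-hydroxy-4,8-dimethyldeca-4,8-dien-1-yl}-5-(2-methylprop-1-en-1-yl)dihydrofuran-2(3H)-one (diastereomer mixture), via lithium enolate 15 (not isolated)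
Conditions: 8 (1.2 equiv), LiN(iPr)2 (1.25 equiv), THF, −78 °C, 45 min; then 14, THF, −78 °C, 1 h; sat. aq NH4Cl
Reagents that add atoms: none
Why: Intermolecular aldol addition, in which the kinetically formed lithium enolate of the γ-lactone adds to the unhindered aliphatic aldehyde at −78 °C; the two new centres form unselectively but are erased in the dehydration, and the γ-centre is not touched.

**Step 9**
Reactants: 16 the aldol adduct
Product: 17 (4E,8E)-10-[(tert-butyldiphenylsilyl)oxy]-4,8-dimethyl-1-[(5S)-5-(2-methylprop-1-en-1-yl)-2-oxotetrahydrofuran-3-yl]deca-4,8-dien-1-yl methanesulfonate (diastereomer mixture)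
Conditions: MsCl (1.3 equiv), Et3N (1.6 equiv), CH2Cl2, −20 to 0 °C, 30 min; cold aqueous work-up, used crude
Reagents that add atoms: methanesulfonyl chloride (MsCl), CS(=O)(=O)Cl
Why: Sulfonylation turns the secondary β-hydroxyl into a leaving group for the elimination.

**Step 10**
Reactants: 17 the mesylate
Product: 18 (S,E)-3-{(4E,8E)-10-[(tert-butyldiphenylsilyl)oxy]-4,8-dimethyldeca-4,8-dien-1-ylidene}-5-(2-methylprop-1-en-1-yl)dihydrofuran-2(3H)-one
Conditions: DBU (2 equiv), toluene, 0 °C to rt, 2 h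
Reagents that add atoms: none
Why: E1cB β-elimination through the lactone enolate converges both diastereomers on the conjugated exocyclic alkene with the thermodynamically preferred (E) geometry (chain anti to the carbonyl), the minor (Z) isomer being removed by chromatography.

**Step 11**
Reactants: 18 the silyl-protected alkylidene lactone
Product: 19 (S,E)-3-[(4E,8E)-10-hydroxy-4,8-dimethyldeca-4,8-dien-1-ylidene]-5-(2-methylprop-1-en-1-yl)dihydrofuran-2(3H)-one
Conditions: Bu4NF (1.5 equiv), AcOH (1.5 equiv), THF, 0 °C to rt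
Reagents that add atoms: none
Why: Fluoride-mediated desilylation, buffered with AcOH so the alkylidene lactone meets no free alkoxide, releases the primary allylic alcohol.

**Step 12**
Reactants: 19 the allylic alcohol
Product: 20 (2E,6E,10E)-3,7-dimethyl-10-[(5S)-5-(2-methylprop-1-en-1-yl)-2-oxodihydrofuran-3(2H)-ylidene]deca-2,6-dienal
Conditions: activated MnO2 (15 equiv), CH2Cl2, rt, dark
Reagents that add atoms: none
Why: Allylic oxidation with MnO2 touches only the allylic alcohol and gives the (E)-enal without double-bond isomerization or over-oxidation.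

**Step 13**
Reactants: 20 the enal
Product: 21 (S,E)-3-[(4E,8E,10E)-11-iodo-4,8-dimethylundeca-4,8,10-trien-1-ylidene]-5-(2-methylprop-1-en-1-yl)dihydrofuran-2(3H)-one
Conditions: CrCl2 (8 equiv), CHI3 (2.5 equiv), THF/1,4-dioxane 1:6, 0 °C to rt, dark
Reagents that add atoms: iodoform, IC(I)I
Why: Takai olefination, in which the geminal dichromium species formed from CHI3 and divalent chromium adds only to the aldehyde and eliminates to the (E)-vinyl iodide while lactones stay inert.

**Step 14**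
Reactants: 22 tetronic acid (4-hydroxyfuran-2(5H)-one)
Product: 23 4-bromofuran-2(5H)-one
Conditions: (COBr)2 (1.2 equiv), DMF (1.3 equiv), CH2Cl2, 0 °C to rt
Reagents that add atoms: oxalyl bromide, BrC(=O)C(=O)Br
Why: Vilsmeier-type halogenation of the vinylogous acid, in which the bromoiminium salt activates the enol oxygen and bromide replaces it by addition–elimination.

**Step 15**
Reactants: 23 4-bromofuran-2(5H)-one
Product: 24 4-(tributylstannyl)furan-2(5H)-one
Conditions: (Bu3Sn)2 (1.1 equiv), Pd(PPh3)4 (3 mol %), 1,4-dioxane, 80 °C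
Reagents that add atoms: hexabutylditin, CCCC[Sn](CCCC)(CCCC)[Sn](CCCC)(CCCC)CCCC
Why: Palladium-catalyzed stannylation, by oxidative addition of zerovalent palladium into the activated vinyl C–Br bond, transmetalation with the distannane and reductive elimination.

**Step 16**
Reactants: 21 the (E,E)-dienyl iodide; 24 4-(tributylstannyl)furan-2(5H)-one
Product: 25 (S,E)-3-[(4E,8E,10E)-4,8-dimethyl-11-(5-oxo-2,5-dihydrofuran-3-yl)undeca-4,8,10-trien-1-ylidene]-5-(2-methylprop-1-en-1-yl)dihydrofuran-2(3H)-one (target)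
Conditions: Pd2(dba)3 (5 mol %), AsPh3 (40 mol %), CuI (20 mol %), NMP, rt, dark, 12 h
Reagents that add atoms: none
Why: Stille cross-coupling, in which zerovalent palladium inserts into the dienyl C–I bond at room temperature (faster than any ionization of the hindered allylic lactone), CuI speeds transfer of the butenolide from tin, and reductive elimination joins the two sp2 carbons with the (E,E)-diene geometry retained.

**Compound list**
1 | 3-methylbut-2-enal (prenal) | CC(C)=CC=O | starting material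
2 | allylmagnesium bromide | C=CC[Mg]Br | starting material
3 | (S)-6-methylhepta-1,5-dien-4-yl diisopinocampheylborinate | C=CC[C@H](OB([C@@H]1C[C@@H]2C[C@H]([C@H]1C)C2(C)C)[C@@H]1C[C@@H]2C[C@H]([C@H]1C)C2(C)C)C=C(C)C | intermediate
4 | (S)-6-methylhepta-1,5-dien-4-ol | C=CC[C@H](O)C=C(C)C | intermediate
5 | 9-{(4S)-4-[(9-borabicyclo[3.3.1]nonan-9-yl)oxy]-6-methylhept-5-en-1-yl}-9-borabicyclo[3.3.1]nonane | CC(C)=C[C@@H](OB1C2CCCC1CCC2)CCCB1C2CCCC1CCC2 | intermediate
6 | (S)-6-methylhept-5-ene-1,4-diol | CC(C)=C[C@@H](O)CCCO | intermediate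
7 | (5S)-5-(2-methylprop-1-en-1-yl)tetrahydrofuran-2-ol (anomer mixture) | CC(C)=C[C@@H]1CCC(O)O1 | intermediate
8 | (S)-5-(2-methylprop-1-en-1-yl)dihydrofuran-2(3H)-one | CC(C)=C[C@@H]1CCC(=O)O1 | intermediate
9 | (2E,6E)-farnesol | CC(C)=CCC/C(C)=C/CC/C(C)=C/CO | starting material
10 | tert-butyl(diphenyl){[(2E,6E)-3,7,11-trimethyldodeca-2,6,10-trien-1-yl]oxy}silane | CC(C)=CCC/C(C)=C/CC/C(C)=C/CO[Si](c1ccccc1)(c1ccccc1)C(C)(C)C | intermediate
11 | (6E,10E)-3-bromo-12-[(tert-butyldiphenylsilyl)oxy]-2,6,10-trimethyldodeca-6,10-dien-2-ol (racemic) | CC(C)(O)C(Br)CC/C(C)=C/CC/C(C)=C/CO[Si](c1ccccc1)(c1ccccc1)C(C)(C)C | intermediate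
12 | tert-butyl{[(2E,6E)-9-(3,3-dimethyloxiran-2-yl)-3,7-dimethylnona-2,6-dien-1-yl]oxy}diphenylsilane (racemic) | CC1(C)OC1CC/C(C)=C/CC/C(C)=C/CO[Si](c1ccccc1)(c1ccccc1)C(C)(C)C | intermediate
13 | (6E,10E)-12-[(tert-butyldiphenylsilyl)oxy]-2,6,10-trimethyldodeca-6,10-diene-2,3-diol (racemic) | CC(C)(O)C(O)CC/C(C)=C/CC/C(C)=C/CO[Si](c1ccccc1)(c1ccccc1)C(C)(C)C | intermediate
14 | (4E,8E)-10-[(tert-butyldiphenylsilyl)oxy]-4,8-dimethyldeca-4,8-dienal | O=CCC/C(C)=C/CC/C(C)=C/CO[Si](c1ccccc1)(c1ccccc1)C(C)(C)C | intermediate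
15 | lithium enolate of 8, lithium (S)-5-(2-methylprop-1-en-1-yl)-4,5-dihydrofuran-2-olate | CC(C)=C[C@@H]1CC=C(O[Li])O1 | intermediate
16 | (5S)-3-{(4E,8E)-10-[(tert-butyldiphenylsilyl)oxy]-1-hydroxy-4,8-dimethyldeca-4,8-dien-1-yl}-5-(2-methylprop-1-en-1-yl)dihydrofuran-2(3H)-one (diastereomer mixture) | CC(C)=C[C@@H]1CC(C(O)CC/C(C)=C/CC/C(C)=C/CO[Si](c2ccccc2)(c2ccccc2)C(C)(C)C)C(=O)O1 | intermediate
17 | (4E,8E)-10-[(tert-butyldiphenylsilyl)oxy]-4,8-dimethyl-1-[(5S)-5-(2-methylprop-1-en-1-yl)-2-oxotetrahydrofuran-3-yl]deca-4,8-dien-1-yl methanesulfonate (diastereomer mixture) | CC(C)=C[C@@H]1CC(C(OS(C)(=O)=O)CC/C(C)=C/CC/C(C)=C/CO[Si](c2ccccc2)(c2ccccc2)C(C)(C)C)C(=O)O1 | intermediate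
18 | (S,E)-3-{(4E,8E)-10-[(tert-butyldiphenylsilyl)oxy]-4,8-dimethyldeca-4,8-dien-1-ylidene}-5-(2-methylprop-1-en-1-yl)dihydrofuran-2(3H)-one | CC(C)=C[C@@H]1C/C(=C\CC/C(C)=C/CC/C(C)=C/CO[Si](c2ccccc2)(c2ccccc2)C(C)(C)C)C(=O)O1 | intermediate
19 | (S,E)-3-[(4E,8E)-10-hydroxy-4,8-dimethyldeca-4,8-dien-1-ylidene]-5-(2-methylprop-1-en-1-yl)dihydrofuran-2(3H)-one | CC(C)=C[C@@H]1C/C(=C\CC/C(C)=C/CC/C(C)=C/CO)C(=O)O1 | intermediate
20 | (2E,6E,10E)-3,7-dimethyl-10-[(5S)-5-(2-methylprop-1-en-1-yl)-2-oxodihydrofuran-3(2H)-ylidene]deca-2,6-dienal | CC(C)=C[C@@H]1C/C(=C\CC/C(C)=C/CC/C(C)=C/C=O)C(=O)O1 | intermediate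
21 | (S,E)-3-[(4E,8E,10E)-11-iodo-4,8-dimethylundeca-4,8,10-trien-1-ylidene]-5-(2-methylprop-1-en-1-yl)dihydrofuran-2(3H)-one | CC(C)=C[C@@H]1C/C(=C\CC/C(C)=C/CC/C(C)=C/C=C/I)C(=O)O1 | intermediate
22 | tetronic acid (4-hydroxyfuran-2(5H)-one) | OC1=CC(=O)OC1 | starting material
23 | 4-bromofuran-2(5H)-one | BrC1=CC(=O)OC1 | intermediate
24 | 4-(tributylstannyl)furan-2(5H)-one | CCCC[Sn](CCCC)(CCCC)C1=CC(=O)OC1 | intermediate
25 | (S,E)-3-[(4E,8E,10E)-4,8-dimethyl-11-(5-oxo-2,5-dihydrofuran-3-yl)undeca-4,8,10-trien-1-ylidene]-5-(2-methylprop-1-en-1-yl)dihydrofuran-2(3H)-one | CC(C)=C[C@@H]1C/C(=C\CC/C(C)=C/CC/C(C)=C/C=C/C2=CC(=O)OC2)C(=O)O1 | target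

**Step count and risks**
Total steps: 16. Longest linear sequence: 11 steps (9 to 25 through steps 4–13 and 16).

Step 3 (oxidative lactonization of the unprotected diol): the secondary allylic alcohol could be oxidized in competition with the primary one. The fallback sets out from 4 and comes back at 8. Compound 4 is silylated (TBSCl, imidazole, DMF) to (S)-tert-butyl(dimethyl)[(6-methylhepta-1,5-dien-4-yl)oxy]silane F1. Hydroboration with 9-BBN in THF gives 9-{(4S)-4-[(tert-butyldimethylsilyl)oxy]-6-methylhept-5-en-1-yl}-9-borabicyclo[3.3.1]nonane F2, which is oxidized in the same flask (NaOH, H2O2) to (S)-4-[(tert-butyldimethylsilyl)oxy]-6-methylhept-5-en-1-ol F3. TEMPO and PhI(OAc)2 in MeCN/H2O take this to (S)-4-[(tert-butyldimethylsilyl)oxy]-6-methylhept-5-enoic acid F4. Bu4NF in THF frees (S)-4-hydroxy-6-methylhept-5-enoic acid F5, which closes to 8 on mild acidification (pH 4).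

Step 13 (Takai olefination of a polyfunctional enal): yield and E/Z ratio can be poor, and the dienyl iodide is light-sensitive. The fallback sets out from 20 and comes back at 25, replacing both the chromium and the tin chemistry. A boron–Wittig olefination is used: bis(pinacolatoboryl)methane is deprotonated with lithium 2,2,6,6-tetramethylpiperidide in THF at 0 °C, then 20 is added at −78 °C. This gives (S,E)-3-[(4E,8E,10E)-4,8-dimethyl-11-(4,4,5,5-tetramethyl-1,3,2-dioxaborolan-2-yl)undeca-4,8,10-trien-1-ylidene]-5-(2-methylprop-1-en-1-yl)dihydrofuran-2(3H)-one F6. Suzuki–Miyaura coupling of F6 with bromofuranone 23 (PdCl2(dppf), K3PO4, THF/H2O, 40 °C) gives 25.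

Step 16 (Stille coupling of the electron-poor stannylbutenolide with a sensitive dienyl iodide): transmetalation may be slow and the polyene may degrade. The fallback sets out from 20 and comes back at 25, building the butenolide ring instead of coupling it. Horner–Wadsworth–Emmons olefination of 20 with dimethyl [3-(tert-butyldimethylsilyloxy)-2-oxopropyl]phosphonate (LiCl, iPr2NEt, MeCN, rt) gives (S,E)-3-{(4E,8E,10E)-13-[(tert-butyldimethylsilyl)oxy]-4,8-dimethyl-12-oxotrideca-4,8,10-trien-1-ylidene}-5-(2-methylprop-1-en-1-yl)dihydrofuran-2(3H)-one F7. HF·pyridine in THF frees (S,E)-3-[(4E,8E,10E)-13-hydroxy-4,8-dimethyl-12-oxotrideca-4,8,10-trien-1-ylidene]-5-(2-methylprop-1-en-1-yl)dihydrofuran-2(3H)-one F8. Heating F8 with Ph3P=C=C=O in toluene at 90 °C acylates the hydroxyl to (3E,5E,9E)-6,10-dimethyl-13-[(5S)-5-(2-methylprop-1-en-1-yl)-2-oxodihydrofuran-3(2H)-ylidene]-2-oxotrideca-3,5,9-trien-1-yl (triphenylphosphoranylidene)acetate F9, which closes by intramolecular Wittig reaction onto the ketone to give 25.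

**Further compounds**
F1 | step 3 | (S)-tert-butyl(dimethyl)[(6-methylhepta-1,5-dien-4-yl)oxy]silane | C=CC[C@H](O[Si](C)(C)C(C)(C)C)C=C(C)C
F2 | step 3 | 9-{(4S)-4-[(tert-butyldimethylsilyl)oxy]-6-methylhept-5-en-1-yl}-9-borabicyclo[3.3.1]nonane | CC(C)=C[C@@H](O[Si](C)(C)C(C)(C)C)CCCB1C2CCCC1CCC2
F3 | step 3 | (S)-4-[(tert-butyldimethylsilyl)oxy]-6-methylhept-5-en-1-ol | CC(C)=C[C@@H](O[Si](C)(C)C(C)(C)C)CCCO
F4 | step 3 | (S)-4-[(tert-butyldimethylsilyl)oxy]-6-methylhept-5-enoic acid | CC(C)=C[C@@H](O[Si](C)(C)C(C)(C)C)CCC(=O)O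
F5 | step 3 | (S)-4-hydroxy-6-methylhept-5-enoic acid | CC(C)=C[C@@H](O)CCC(=O)O
F6 | step 13 | (S,E)-3-[(4E,8E,10E)-4,8-dimethyl-11-(4,4,5,5-tetramethyl-1,3,2-dioxaborolan-2-yl)undeca-4,8,10-trien-1-ylidene]-5-(2-methylprop-1-en-1-yl)dihydrofuran-2(3H)-one | CC(C)=C[C@@H]1C/C(=C\CC/C(C)=C/CC/C(C)=C/C=C/B2OC(C)(C)C(C)(C)O2)C(=O)O1
F7 | step 16 | (S,E)-3-{(4E,8E,10E)-13-[(tert-butyldimethylsilyl)oxy]-4,8-dimethyl-12-oxotrideca-4,8,10-trien-1-ylidene}-5-(2-methylprop-1-en-1-yl)dihydrofuran-2(3H)-one | CC(C)=C[C@@H]1C/C(=C\CC/C(C)=C/CC/C(C)=C/C=C/C(=O)CO[Si](C)(C)C(C)(C)C)C(=O)O1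
F8 | step 16 | (S,E)-3-[(4E,8E,10E)-13-hydroxy-4,8-dimethyl-12-oxotrideca-4,8,10-trien-1-ylidene]-5-(2-methylprop-1-en-1-yl)dihydrofuran-2(3H)-one | CC(C)=C[C@@H]1C/C(=C\CC/C(C)=C/CC/C(C)=C/C=C/C(=O)CO)C(=O)O1
F9 | step 16 | (3E,5E,9E)-6,10-dimethyl-13-[(5S)-5-(2-methylprop-1-en-1-yl)-2-oxodihydrofuran-3(2H)-ylidene]-2-oxotrideca-3,5,9-trien-1-yl (triphenylphosphoranylidene)acetate | CC(C)=C[C@@H]1C/C(=C\CC/C(C)=C/CC/C(C)=C/C=C/C(=O)COC(=O)C=P(c2ccccc2)(c2ccccc2)c2ccccc2)C(=O)O1
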